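**Retrosynthetic overview**
1. Target 24 ⇐ acetonide 23 ⇐ C4 allylic alcohol 20 (alkene at C5=C6) by Mitsunobu/allylic-diazene reductive 1,3-transposition, which moves the alkene to (E)-C4=C5; acetate and acetonide are adjusted around it.
2. anti-C9,C10 diol ⇐ α-hydroxy enone 16 (chelation-controlled reduction) ⇐ carbinol 13 by tandem anionic oxy-Cope ring expansion/enolate hydroxylation: C7–C8 is made, C5–C10 is broken, and six-membered ring A (C10, C1, C2, C3, C4, C5) becomes the ten-membered ring.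
3. Enabling feature: C8 lies β to the carbinol carbon C10 and C7 lies two atoms from the methyl-bearing C5, so with C10 as an alkoxide and C5 as a quaternary carbon (CH3, vinyl) the atoms C7=C6–C5–C10(O–)–C9=C8 form a 3-oxido-1,5-diene across the C5–C10 bond of a cyclohexene whose C1=C2 bond is already the Z ring alkene.
4. 13 ⇐ enone 8 + (E)-alkenyllithium 12 from (R)-citronellal (C11 stereocentre); 8 ⇐ 2-methylcyclohexane-1,3-dione 1 by vinylation, enzymatic desymmetrisation, Saegusa–Ito oxidation and Morita–Baylis–Hillman hydroxymethylation.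
5. Order of rings: ring A is present from 1; the ten-membered carbocycle is formed in step 10; the dioxolane (acetonide) is a temporary ring (steps 12–16).

Key step: step 10

Remark: C-numbers in the text follow the target (C1 bears CH2OAc, C1=C2, C3, C4=C5(CH3), C6, C7, C8 bears the side chain with C11 as its stereocentre, C9 and C10 are the carbinol carbons); the yeast reduction of vinyl dione 2 is assumed to follow the sense known for its 2-allyl and 2-propargyl congeners.

Step 1
Reactants: 1 2-methylcyclohexane-1,3-dione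
Product: 2 2-methyl-2-vinylcyclohexane-1,3-dione
Conditions: KOt-Bu, THF, −78 °C; phenyl(vinyl)iodonium tetrafluoroborate, −78 °C → rt
Reagents that add atoms: phenyl(vinyl)iodonium tetrafluoroborate, C=C[I+]c1ccccc1.F[B-](F)(F)F
Why: C-Vinylation of the enolate of a 2-substituted cyclic 1,3-dione with an alkenyl(aryl)iodonium salt (ligand coupling at hypervalent iodine) is a known route to a vinyl-bearing quaternary carbon; the product is still achiral and its quaternary carbon becomes C5.

Step 2
Reactants: 2 2-methyl-2-vinylcyclohexane-1,3-dione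
Product: 3 (2S,3S)-3-hydroxy-2-methyl-2-vinylcyclohexan-1-one
Conditions: baker's yeast, sucrose, H2O, 30 °C
Reagents that add atoms: none
Why: Enantiotopic-group-selective enzymatic ketone reduction of 2,2-disubstituted cyclohexane-1,3-diones, established for the 2-allyl and 2-propargyl congeners, should deliver hydride to one carbonyl from the face of the methyl group and thereby set the carbinol centre (future C4) and, by desymmetrisation, the quaternary centre (future C5).

Step 3
Reactants: 3 (2S,3S)-3-hydroxy-2-methyl-2-vinylcyclohexan-1-one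
Product: 4 (2S,3S)-3-[(tert-butyldimethylsilyl)oxy]-2-methyl-2-vinylcyclohexan-1-one
Conditions: TBSOTf, 2,6-lutidine, CH2Cl2, −78 → 0 °C
Reagents that add atoms: tert-butyldimethylsilyl trifluoromethanesulfonate, CC(C)(C)[Si](C)(C)OS(=O)(=O)C(F)(F)F
Why: Silylation with the silyl triflate and a hindered pyridine base protects the hindered secondary alcohol under conditions that do not provoke retro-aldol cleavage of the β-hydroxy ketone.

Step 4
Reactants: 4 (2S,3S)-3-[(tert-butyldimethylsilyl)oxy]-2-methyl-2-vinylcyclohexan-1-one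
Product: 6 (5S,6S)-5-[(tert-butyldimethylsilyl)oxy]-6-methyl-6-vinylcyclohex-2-en-1-one, via trimethylsilyl enol ether 5 (not isolated)
Conditions: LiN(iPr)2, Me3SiCl, THF, −78 °C; then Pd(OAc)2, MeCN, rt
Reagents that add atoms: none
Why: Only one α-carbon of 4 carries hydrogen, so enolisation is regiospecific, and Saegusa–Ito oxidation of the silyl enol ether gives the enone that will become C10(=O)–C1=C2.

Step 5
Reactants: 6 (5S,6S)-5-[(tert-butyldimethylsilyl)oxy]-6-methyl-6-vinylcyclohex-2-en-1-one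
Product: 7 (5S,6S)-5-[(tert-butyldimethylsilyl)oxy]-2-(hydroxymethyl)-6-methyl-6-vinylcyclohex-2-en-1-one
Conditions: aq. CH2O, DMAP (cat.), THF, rt
Reagents that add atoms: formaldehyde, C=O
Why: Morita–Baylis–Hillman hydroxymethylation of a cyclohex-2-enone with aqueous formaldehyde under nucleophilic amine catalysis attaches the future CH2OAc carbon to the enone α-carbon (future C1).

Step 6
Reactants: 7 (5S,6S)-5-[(tert-butyldimethylsilyl)oxy]-2-(hydroxymethyl)-6-methyl-6-vinylcyclohex-2-en-1-one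
Product: 8 (5S,6S)-5-[(tert-butyldimethylsilyl)oxy]-2-{[(tert-butyldimethylsilyl)oxy]methyl}-6-methyl-6-vinylcyclohex-2-en-1-one
Conditions: TBSCl, imidazole, DMF, rt
Reagents that add atoms: tert-butyldimethylsilyl chloride, CC(C)(C)[Si](C)(C)Cl
Why: Routine silylation masks the primary allylic alcohol against the organolithium and the potassium amide used next.

Step 7
Reactants: 9 (R)-citronellal [(3R)-3,7-dimethyloct-6-enal]
Product: 10 (3R)-3,7-dimethyloct-6-en-1-yne
Conditions: C4F9SO2F, P2-Et phosphazene base, DMF, −10 °C → rt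
Reagents that add atoms: none
Why: O-Sulfonylation of the aldehyde enolate gives an alkenyl nonaflate that eliminates under the phosphazene base to the terminal alkyne (one-pot conversion of an enolisable aldehyde into an alkyne); the stereocentre (future C11) is β to the carbonyl and stays untouched.

Step 8
Reactants: 10 (3R)-3,7-dimethyloct-6-en-1-yne
Product: 11 (1E,3R)-1-iodo-3,7-dimethylocta-1,6-diene
Conditions: Cp2Zr(H)Cl, THF, rt; then I2, 0 °C
Reagents that add atoms: iodine, II
Why: syn-Hydrozirconation of the terminal alkyne places zirconium on the terminal carbon and iodinolysis with retention gives the E-alkenyl iodide, the trisubstituted alkene being inert to the zirconium hydride.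

Step 9
Reactants: 11 (1E,3R)-1-iodo-3,7-dimethylocta-1,6-diene; 8 (5S,6S)-5-[(tert-butyldimethylsilyl)oxy]-2-{[(tert-butyldimethylsilyl)oxy]methyl}-6-methyl-6-vinylcyclohex-2-en-1-one
Product: 13 (1R,5S,6S)-5-[(tert-butyldimethylsilyl)oxy]-2-{[(tert-butyldimethylsilyl)oxy]methyl}-1-[(1E,3R)-3,7-dimethylocta-1,6-dien-1-yl]-6-methyl-6-vinylcyclohex-2-en-1-ol, via alkenyllithium 12 (not isolated)
Conditions: 11, t-BuLi (2 equiv), Et2O, −78 °C; then 8, THF, −78 → −40 °C; aq. NH4Cl
Reagents that add atoms: none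
Why: Iodine–lithium exchange retains the E geometry and the alkenyllithium adds 1,2 to the hindered enone carbonyl from the face of the C5 methyl group, anti to the vinyl and silyloxy groups, which sets the C10 carbinol centre (1R), a centre that is erased again in step 10.

Step 10
Reactants: 13 (1R,5S,6S)-5-[(tert-butyldimethylsilyl)oxy]-2-{[(tert-butyldimethylsilyl)oxy]methyl}-1-[(1E,3R)-3,7-dimethylocta-1,6-dien-1-yl]-6-methyl-6-vinylcyclohex-2-en-1-ol
Product: 16 (1Z,4S,5E,8S,9R)-4-[(tert-butyldimethylsilyl)oxy]-1-{[(tert-butyldimethylsilyl)oxy]methyl}-9-hydroxy-5-methyl-8-[(2R)-6-methylhept-5-en-2-yl]cyclodeca-1,5-dien-10-one (target numbering), via potassium alkoxide 14 (not isolated), via potassium dienolate 15 (not isolated)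
Conditions: KN(SiMe3)2, 18-crown-6, THF, 0 °C → rt; then 2-(phenylsulfonyl)-3-phenyloxaziridine, −78 °C; aq. NH4Cl
Reagents that add atoms: 2-(phenylsulfonyl)-3-phenyloxaziridine, O1N(S(=O)(=O)c2ccccc2)C1c1ccccc1
Why: The potassium alkoxide is a 3-oxido-1,5-diene (C7=C6–C5–C10(O–)–C9=C8) and undergoes the charge-accelerated [3,3] shift of an anionic oxy-Cope rearrangement, the closest known reaction type being the ring expansion of 1,2-dialkenylcyclohexanols to cyclodec-5-enones; C7–C8 is formed, C5–C10 is broken and the regiodefined dienolate 15 results. The ten-membered ring is therefore closed by a four-atom sigmatropic ring expansion of ring A through a chair transition state, not by an end-to-end macrocyclisation. C8 (S) is set by chirality transfer from C5: in the chair the ring bond C5–C4 and the E-alkene substituent C11 are equatorial, which also gives the E geometry of C5=C6, and since C10 is destroyed its epimer would funnel into the same C8 configuration. C9 (R) is set in the same flask when the oxaziridine transfers oxygen to the enolate face anti to the branched C11 substituent (C8–H in the enolate plane to avoid allylic 1,3-strain), trans to the side chain as in kinetic trapping of 3-substituted cyclic enolates. The step needs the [3,3] path to win over [1,3] shift and fragmentation and the exocyclic diene to react in place of the endocyclic C1=C2 alkene; the gauche, chair-compatible disposition of the two alkenyl groups on adjacent ring carbons and the crown-ether-separated alkoxide secure the first, and the strained bicyclic transition state of the alternative secures the second. Only silyl ethers are present, so base and oxidant have no other site of attack.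

Step 11
Reactants: 16 (1Z,4S,5E,8S,9R)-4-[(tert-butyldimethylsilyl)oxy]-1-{[(tert-butyldimethylsilyl)oxy]methyl}-9-hydroxy-5-methyl-8-[(2R)-6-methylhept-5-en-2-yl]cyclodeca-1,5-dien-10-one
Product: 17 (1Z,4S,5E,8S,9R,10S)-4-[(tert-butyldimethylsilyl)oxy]-1-{[(tert-butyldimethylsilyl)oxy]methyl}-5-methyl-8-[(2R)-6-methylhept-5-en-2-yl]cyclodeca-1,5-diene-9,10-diol (target numbering)
Conditions: Zn(BH4)2, Et2O, −20 °C; aq. NH4Cl
Reagents that add atoms: none
Why: Zinc chelates the C9 hydroxyl and the C10 carbonyl and hydride adds 1,2 to the carbonyl face syn to C9–H (chelation-controlled reduction of an α-hydroxy ketone), giving the anti-(9R,10S) diol.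

Step 12
Reactants: 17 (1Z,4S,5E,8S,9R,10S)-4-[(tert-butyldimethylsilyl)oxy]-1-{[(tert-butyldimethylsilyl)oxy]methyl}-5-methyl-8-[(2R)-6-methylhept-5-en-2-yl]cyclodeca-1,5-diene-9,10-diol
Product: 18 9,10-O-isopropylidene acetal (acetonide) of 17
Conditions: Me2C(OMe)2, PPTS (cat.), CH2Cl2, rt
Reagents that add atoms: 2,2-dimethoxypropane, COC(C)(C)OC
Why: Acid-catalysed transacetalisation engages only the vicinal diol, leaves the silyl ethers and ensures that the C4 hydroxyl is the only free secondary alcohol in step 15.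

Step 13
Reactants: 18 9,10-O-isopropylidene acetal of 17
Product: 19 (1Z,4S,5E,8S,9R,10S)-1-(hydroxymethyl)-9,10-(isopropylidenedioxy)-5-methyl-8-[(2R)-6-methylhept-5-en-2-yl]cyclodeca-1,5-dien-4-ol (target numbering)
Conditions: Bu4NF, THF, 0 °C → rt; aq. NH4Cl
Reagents that add atoms: none
Why: Fluoride cleaves the primary and the secondary silyl ether and does not touch the acetonide.

Step 14
Reactants: 19 (1Z,4S,5E,8S,9R,10S)-1-(hydroxymethyl)-9,10-(isopropylidenedioxy)-5-methyl-8-[(2R)-6-methylhept-5-en-2-yl]cyclodeca-1,5-dien-4-ol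
Product: 20 [(1Z,4S,5E,8S,9R,10S)-4-hydroxy-9,10-(isopropylidenedioxy)-5-methyl-8-[(2R)-6-methylhept-5-en-2-yl]cyclodeca-1,5-dien-1-yl]methyl acetate (target numbering)
Conditions: AcCl, 2,4,6-collidine, CH2Cl2, −78 °C
Reagents that add atoms: acetyl chloride, CC(=O)Cl
Why: Acetyl chloride with a hindered pyridine base at low temperature acylates the primary allylic alcohol much faster than the hindered secondary C4 alcohol (selective acylation of primary over secondary alcohols).

Step 15
Reactants: 20 [(1Z,4S,5E,8S,9R,10S)-4-hydroxy-9,10-(isopropylidenedioxy)-5-methyl-8-[(2R)-6-methylhept-5-en-2-yl]cyclodeca-1,5-dien-1-yl]methyl acetate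
Product: 23 [(1Z,4E,8S,9R,10S)-9,10-(isopropylidenedioxy)-5-methyl-8-[(2R)-6-methylhept-5-en-2-yl]cyclodeca-1,4-dien-1-yl]methyl acetate, via sulfonylhydrazine adduct 21 (not isolated), via allylic diazene 22 (not isolated)
Conditions: PPh3, DEAD, 2-nitrobenzenesulfonylhydrazide, N-methylmorpholine, −30 °C → rt
Reagents that add atoms: none
Why: Mitsunobu displacement of the C4 alcohol by the sulfonylhydrazide with inversion, loss of 2-nitrobenzenesulfinic acid and retro-ene loss of N2 from the allylic diazene deliver hydrogen to C6 and move the alkene to C4=C5 (reductive 1,3-transposition of allylic alcohols); after inversion the C4–N bond stands perpendicular to the C5=C6 plane with C3 anti to C6, so that the E alkene should result.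

Step 16
Reactants: 23 [(1Z,4E,8S,9R,10S)-9,10-(isopropylidenedioxy)-5-methyl-8-[(2R)-6-methylhept-5-en-2-yl]cyclodeca-1,4-dien-1-yl]methyl acetate
Product: 24 [(1Z,4E,8S,9R,10S)-9,10-dihydroxy-5-methyl-8-[(2R)-6-methylhept-5-en-2-yl]cyclodeca-1,4-dien-1-yl]methyl acetate (target)
Conditions: AcOH–H2O (4:1), 40 °C
Reagents that add atoms: none
Why: Mild aqueous acetic acid hydrolyses the dioxolane and leaves the allylic acetate and the skipped diene intact, giving the target.

**Compound list**
1 | 2-methylcyclohexane-1,3-dione | CC1C(=O)CCCC1=O | starting material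
2 | 2-methyl-2-vinylcyclohexane-1,3-dione | C=CC1(C)C(=O)CCCC1=O | intermediate
3 | (2S,3S)-3-hydroxy-2-methyl-2-vinylcyclohexan-1-one | O=C1CCC[C@H](O)[C@]1(C)C=C | intermediate
4 | (2S,3S)-3-[(tert-butyldimethylsilyl)oxy]-2-methyl-2-vinylcyclohexan-1-one | O=C1CCC[C@H](O[Si](C)(C)C(C)(C)C)[C@]1(C)C=C | intermediate
5 | trimethylsilyl enol ether of 4 (not isolated) | C[Si](C)(C)OC1=CCC[C@H](O[Si](C)(C)C(C)(C)C)[C@]1(C)C=C | intermediate
6 | (5S,6S)-5-[(tert-butyldimethylsilyl)oxy]-6-methyl-6-vinylcyclohex-2-en-1-one | O=C1C=CC[C@H](O[Si](C)(C)C(C)(C)C)[C@]1(C)C=C | intermediate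
7 | (5S,6S)-5-[(tert-butyldimethylsilyl)oxy]-2-(hydroxymethyl)-6-methyl-6-vinylcyclohex-2-en-1-one | O=C1C(CO)=CC[C@H](O[Si](C)(C)C(C)(C)C)[C@]1(C)C=C | intermediate
8 | (5S,6S)-5-[(tert-butyldimethylsilyl)oxy]-2-{[(tert-butyldimethylsilyl)oxy]methyl}-6-methyl-6-vinylcyclohex-2-en-1-one | O=C1C(CO[Si](C)(C)C(C)(C)C)=CC[C@H](O[Si](C)(C)C(C)(C)C)[C@]1(C)C=C | intermediate
9 | (R)-citronellal, (3R)-3,7-dimethyloct-6-enal | O=CC[C@H](C)CCC=C(C)C | starting material
10 | (3R)-3,7-dimethyloct-6-en-1-yne | C#C[C@H](C)CCC=C(C)C | intermediate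
11 | (1E,3R)-1-iodo-3,7-dimethylocta-1,6-diene | I/C=C/[C@H](C)CCC=C(C)C | intermediate
12 | (1E,3R)-3,7-dimethylocta-1,6-dien-1-yllithium (not isolated) | [Li]/C=C/[C@H](C)CCC=C(C)C | intermediate
13 | (1R,5S,6S)-5-[(tert-butyldimethylsilyl)oxy]-2-{[(tert-butyldimethylsilyl)oxy]methyl}-1-[(1E,3R)-3,7-dimethylocta-1,6-dien-1-yl]-6-methyl-6-vinylcyclohex-2-en-1-ol | O[C@]1(/C=C/[C@H](C)CCC=C(C)C)C(CO[Si](C)(C)C(C)(C)C)=CC[C@H](O[Si](C)(C)C(C)(C)C)[C@]1(C)C=C | intermediate
14 | potassium alkoxide of 13 (not isolated) | [K]O[C@]1(/C=C/[C@H](C)CCC=C(C)C)C(CO[Si](C)(C)C(C)(C)C)=CC[C@H](O[Si](C)(C)C(C)(C)C)[C@]1(C)C=C | intermediate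
15 | ring-expanded potassium dienolate (C9=C10–OK, C1=C2 Z, C5=C6 E, 4S, 8S; not isolated) | CC(C)(C)[Si](C)(C)OC/C1=C/C[C@H](O[Si](C)(C)C(C)(C)C)/C(C)=C/C[C@@H]([C@H](C)CCC=C(C)C)/C=C1\O[K] | intermediate
16 | (1Z,4S,5E,8S,9R)-4-[(tert-butyldimethylsilyl)oxy]-1-{[(tert-butyldimethylsilyl)oxy]methyl}-9-hydroxy-5-methyl-8-[(2R)-6-methylhept-5-en-2-yl]cyclodeca-1,5-dien-10-one (target numbering) | CC(C)(C)[Si](C)(C)OC/C1=C/C[C@H](O[Si](C)(C)C(C)(C)C)/C(C)=C/C[C@@H]([C@H](C)CCC=C(C)C)[C@@H](O)C1=O | intermediate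
17 | (1Z,4S,5E,8S,9R,10S)-4-[(tert-butyldimethylsilyl)oxy]-1-{[(tert-butyldimethylsilyl)oxy]methyl}-5-methyl-8-[(2R)-6-methylhept-5-en-2-yl]cyclodeca-1,5-diene-9,10-diol (target numbering) | CC(C)(C)[Si](C)(C)OC/C1=C/C[C@H](O[Si](C)(C)C(C)(C)C)/C(C)=C/C[C@@H]([C@H](C)CCC=C(C)C)[C@@H](O)[C@H]1O | intermediate
18 | 9,10-O-isopropylidene acetal (acetonide) of 17 | CC(C)(C)[Si](C)(C)OC/C1=C/C[C@H](O[Si](C)(C)C(C)(C)C)/C(C)=C/C[C@@H]([C@H](C)CCC=C(C)C)[C@@H]2[C@H]1OC(C)(C)O2 | intermediate
19 | (1Z,4S,5E,8S,9R,10S)-1-(hydroxymethyl)-9,10-(isopropylidenedioxy)-5-methyl-8-[(2R)-6-methylhept-5-en-2-yl]cyclodeca-1,5-dien-4-ol (target numbering) | OC/C1=C/C[C@H](O)/C(C)=C/C[C@@H]([C@H](C)CCC=C(C)C)[C@@H]2[C@H]1OC(C)(C)O2 | intermediate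
20 | [(1Z,4S,5E,8S,9R,10S)-4-hydroxy-9,10-(isopropylidenedioxy)-5-methyl-8-[(2R)-6-methylhept-5-en-2-yl]cyclodeca-1,5-dien-1-yl]methyl acetate (target numbering) | CC(=O)OC/C1=C/C[C@H](O)/C(C)=C/C[C@@H]([C@H](C)CCC=C(C)C)[C@@H]2[C@H]1OC(C)(C)O2 | intermediate
21 | (4R)-4-[1-(2-nitrobenzenesulfonyl)hydrazin-1-yl] analogue of 20, C4 inverted (not isolated) | CC(=O)OC/C1=C/C[C@@H](N(N)S(=O)(=O)c3ccccc3[N+](=O)[O-])/C(C)=C/C[C@@H]([C@H](C)CCC=C(C)C)[C@@H]2[C@H]1OC(C)(C)O2 | intermediate
22 | (4R)-4-diazenyl analogue of 20, allylic diazene (not isolated) | CC(=O)OC/C1=C/C[C@@H](N=N)/C(C)=C/C[C@@H]([C@H](C)CCC=C(C)C)[C@@H]2[C@H]1OC(C)(C)O2 | intermediate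
23 | [(1Z,4E,8S,9R,10S)-9,10-(isopropylidenedioxy)-5-methyl-8-[(2R)-6-methylhept-5-en-2-yl]cyclodeca-1,4-dien-1-yl]methyl acetate | CC(=O)OC/C1=C/C/C=C(\C)CC[C@@H]([C@H](C)CCC=C(C)C)[C@@H]2[C@H]1OC(C)(C)O2 | intermediate
24 | [(1Z,4E,8S,9R,10S)-9,10-dihydroxy-5-methyl-8-[(2R)-6-methylhept-5-en-2-yl]cyclodeca-1,4-dien-1-yl]methyl acetate | CC(=O)OC/C1=C/C/C=C(\C)CC[C@@H]([C@H](C)CCC=C(C)C)[C@@H](O)[C@H]1O | target

**Totals and risks**
Total step count: 16. Longest linear sequence: 14 steps (steps 1–6 and 9–16).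

Steps most likely to fail:

1. Step 10. The facial selectivity of oxygen transfer to the ring-expanded enolate may be low or reversed, because attack from the periphery of the ten-membered ring can override the preference for attack anti to the side chain. Fallback (inversion in place of direct facial control): starting from 13, the rearrangement–oxygenation is then run to the C9 epimer of 16, the (9S)-hydroxy ketone F1. Tf2O and pyridine (CH2Cl2, −40 °C) give the α-triflyloxy ketone F2. Displacement with Bu4N+ NO2– in DMF goes with inversion at C9 to the nitrite ester F3, and its hydrolysis on aqueous work-up returns to the route at 16.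

2. Step 15. The Mitsunobu displacement at the hindered allylic C4 carbinol may be slow or may take the SN2′ course, and the alkene geometry may erode. Fallback (hydride addition to a C=N bond in place of substitution at carbon): starting from 20, Dess–Martin periodinane (CH2Cl2, rt) gives the C4 enone F4. p-Toluenesulfonylhydrazide (EtOH, rt) gives the tosylhydrazone F5. Catecholborane (CHCl3, 0 °C), then NaOAc·3H2O (reflux), adds hydride to C4 and expels p-toluenesulfinate to give allylic diazene 22 together with its C4 epimer, the (4S)-diazene F6. Both lose N2 with hydrogen shift to C6, returning to the route at 23.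

3. Step 2. Methyl and vinyl are similar in size, so the enzyme may discriminate poorly between the two carbonyl faces and the two enantiotopic carbonyl groups, which would erode the configuration at the quaternary carbon. Fallback (established substrate, vinyl group made afterwards): starting from 1, C-allylation (allyl bromide, aq. NaOH, rt) gives 2-allyl-2-methylcyclohexane-1,3-dione F7. Baker's yeast gives (2S,3S)-2-allyl-3-hydroxy-2-methylcyclohexan-1-one F8. TBSOTf and 2,6-lutidine give the silyl ether F9. Alkene isomerisation (RuHCl(CO)(PPh3)3, toluene, 80 °C) gives the (E)-prop-1-enyl ketone F10. Ethenolysis (ethylene, second-generation Grubbs catalyst, CH2Cl2, 40 °C) shortens it to the vinyl group and returns to the route at 4.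

Further compounds
F1 | step 10 | (1Z,4S,5E,8S,9S)-4-[(tert-butyldimethylsilyl)oxy]-1-{[(tert-butyldimethylsilyl)oxy]methyl}-9-hydroxy-5-methyl-8-[(2R)-6-methylhept-5-en-2-yl]cyclodeca-1,5-dien-10-one, C9 epimer of 16 | CC(C)(C)[Si](C)(C)OC/C1=C/C[C@H](O[Si](C)(C)C(C)(C)C)/C(C)=C/C[C@@H]([C@H](C)CCC=C(C)C)[C@H](O)C1=O
F2 | step 10 | 9-O-trifluoromethanesulfonate of F1 | CC(C)(C)[Si](C)(C)OC/C1=C/C[C@H](O[Si](C)(C)C(C)(C)C)/C(C)=C/C[C@@H]([C@H](C)CCC=C(C)C)[C@H](OS(=O)(=O)C(F)(F)F)C1=O
F3 | step 10 | (9R)-nitrite ester of 16 | CC(C)(C)[Si](C)(C)OC/C1=C/C[C@H](O[Si](C)(C)C(C)(C)C)/C(C)=C/C[C@@H]([C@H](C)CCC=C(C)C)[C@@H](ON=O)C1=O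
F4 | step 15 | [(1Z,5E,8S,9R,10S)-9,10-(isopropylidenedioxy)-5-methyl-8-[(2R)-6-methylhept-5-en-2-yl]-4-oxocyclodeca-1,5-dien-1-yl]methyl acetate | CC(=O)OC/C1=C/CC(=O)/C(C)=C/C[C@@H]([C@H](C)CCC=C(C)C)[C@@H]2[C@H]1OC(C)(C)O2
F5 | step 15 | p-toluenesulfonylhydrazone of F4 | CC(=O)OC/C1=C/CC(=NNS(=O)(=O)c3ccc(C)cc3)/C(C)=C/C[C@@H]([C@H](C)CCC=C(C)C)[C@@H]2[C@H]1OC(C)(C)O2
F6 | step 15 | (4S)-4-diazenyl analogue of 20, C4 epimer of 22 | CC(=O)OC/C1=C/C[C@H](N=N)/C(C)=C/C[C@@H]([C@H](C)CCC=C(C)C)[C@@H]2[C@H]1OC(C)(C)O2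
F7 | step 2 | 2-allyl-2-methylcyclohexane-1,3-dione | C=CCC1(C)C(=O)CCCC1=O
F8 | step 2 | (2S,3S)-2-allyl-3-hydroxy-2-methylcyclohexan-1-one | O=C1CCC[C@H](O)[C@]1(C)CC=C
F9 | step 2 | (2S,3S)-2-allyl-3-[(tert-butyldimethylsilyl)oxy]-2-methylcyclohexan-1-one | O=C1CCC[C@H](O[Si](C)(C)C(C)(C)C)[C@]1(C)CC=C
F10 | step 2 | (2S,3S)-3-[(tert-butyldimethylsilyl)oxy]-2-methyl-2-[(1E)-prop-1-en-1-yl]cyclohexan-1-one | O=C1CCC[C@H](O[Si](C)(C)C(C)(C)C)[C@]1(C)/C=C/C
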